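**Plan**

- Retrosynthesis: the ring B carboxyl is kept as a benzyl ester until the end. The depside bond from the ring A carbonyl to the ring B oxygen is cut to give an acid and a phenol. Ring B is cut at C2–C3 and C4–C5 into an oxygenated butadiene and a 2-alkynoate. Ring A is cut at aryl–CO2H and aryl–heptyl.
- Forward: the ynoate (one step) and the diene (three steps) are made separately. Ring B arises by cycloaddition and aromatisation. The ring A acid is built in three steps on a purchased bromoarene. The rings are joined by esterification, and hydrogenolysis frees the acid.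
- Feature (ring B numbered C1 = carbon bearing the depside oxygen, C3 = pentyl, C4 = carboxyl, C5 = methoxy): the C1 and C5 oxygens are meta to each other, and C3/C4 carry the alkyl/carboxyl pair of an alkynoate. C1 can therefore come from a silyl enol ether carbon and C5 from a ketene acetal carbon of one diene, so the free hydroxyl and the methyl ether are set without protecting-group exchange.
- Stereochemistry: the target has no stereocentre and no stereogenic double bond; only regiochemistry has to be controlled (steps 5 and 7).

Key step: step 5

Remark on the chemistry: diene 11 is moisture-sensitive and is assumed to be distilled and used at once; heptylmagnesium bromide is taken as a purchased ethereal solution.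

**Route**

Step 1
Reactants: 1 1-heptyne; 2 benzyl chloroformate
Product: 4 benzyl oct-2-ynoate, via lithium hept-1-yn-1-ide 3 (not isolated)
Conditions: n-BuLi, THF, −78 °C; cannulated into ClCO2Bn, THF, −78 → 0 °C
Reagents that add atoms: none
Why: Deprotonation of the terminal alkyne gives acetylide 3, and its C-acylation by the chloroformate (acetylide added to the electrophile to avoid a second addition) is the standard alkynoate synthesis.

Step 2
Reactants: 5 acetyl chloride; 6 1,1-dichloroethene
Product: 8 4,4-dichlorobut-3-en-2-one, via 4,4,4-trichlorobutan-2-one 7 (not isolated)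
Conditions: AlCl3, CH2Cl2, 0 °C → rt; ice/HCl; steam distillation
Reagents that add atoms: none
Why: In this Kondakov (Friedel–Crafts-type) alkene acylation the acylium ion adds to the CH2 terminus, the chlorine-stabilised cation takes up chloride to give 7, and β-elimination of HCl on steam distillation should give the conjugated dichlorovinyl ketone.

Step 3
Reactants: 8 4,4-dichlorobut-3-en-2-one
Product: 10 4,4-dimethoxybut-3-en-2-one, via 4-chloro-4-methoxybut-3-en-2-one 9 (not isolated)
Conditions: NaOMe (2.0 equiv), MeOH, 0 °C → rt
Reagents that add atoms: sodium methoxide, C[O-].[Na+]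
Why: Two successive addition–elimination events (nucleophilic vinylic substitution) at the β-carbon of this vinylogous acid chloride replace both chlorides, and limiting methoxide to two equivalents should stop at the ketene acetal.

Step 4
Reactants: 10 4,4-dimethoxybut-3-en-2-one
Product: 11 1,1-dimethoxy-3-(trimethylsilyloxy)buta-1,3-diene
Conditions: TMSCl, Et3N, ZnCl2 (cat.), toluene, 40 °C; filtration under N2, distillation
Reagents that add atoms: chlorotrimethylsilane, C[Si](C)(C)Cl
Why: Soft enolisation of the methyl ketone, the only enolisable site, followed by O-silylation is the usual silyl enol ether route to 2-silyloxybutadienes.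

Step 5
Reactants: 11 1,1-dimethoxy-3-(trimethylsilyloxy)buta-1,3-diene; 4 benzyl oct-2-ynoate
Product: 14 benzyl 4-hydroxy-2-methoxy-6-pentylbenzoate, via cyclohexa-1,4-diene cycloadduct 12 (not isolated), via aryl trimethylsilyl ether 13 (not isolated)
Conditions: 11 (2 equiv), neat, 120 °C, sealed tube; then 1 M HCl, THF, rt
Reagents that add atoms: none
Why: The electron-rich diene and the electron-poor ynoate should combine in a normal-electron-demand Diels–Alder reaction that is one-step but non-synchronous: the unsubstituted CH2 terminus of 11 bonds to the pentyl-bearing β-carbon of 4 (ring B C2–C3) ahead of the bond from the ketene acetal carbon to the α-carbon (C5–C4). The closest known reaction type is the benzannulation of 1,1-dialkoxy-3-silyloxybutadienes with alkynoates to 4-hydroxy-2-alkoxy-6-alkylbenzoates. Ring B, the only ring formed, closes by this intermolecular [4+2] cycloaddition to give cyclohexa-1,4-diene 12, which aromatises by 1,4-elimination of methanol to silyl ether 13, and the acidic work-up cleaves the O–Si bond. No stereocentre is created. The step needs regioselectivity only, which is secured by matched polarisation: the three oxygen donors place the largest HOMO coefficient on the CH2 terminus of 11, and the ester places the largest LUMO coefficient on the β-carbon of 4. Because the acetal carbon can lose only methanol while the enol ether oxygen is carried as a silyl ether, the C5 methoxy and the free C1 hydroxyl emerge chemically distinct.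

Step 6
Reactants: 15 1-bromo-3,5-dimethoxybenzene; 16 heptylmagnesium bromide
Product: 17 1-heptyl-3,5-dimethoxybenzene
Conditions: Ni(dppp)Cl2 (cat.), Et2O, reflux
Reagents that add atoms: none
Why: Kumada–Corriu coupling (oxidative addition of the aryl bromide, transmetalation from the primary alkyl Grignard, reductive elimination) should join aryl and heptyl, with the chelating dppp ligand suppressing β-hydride elimination.

Step 7
Reactants: 17 1-heptyl-3,5-dimethoxybenzene
Product: 18 2-bromo-1-heptyl-3,5-dimethoxybenzene
Conditions: NBS (1.0 equiv), MeCN, 0 °C → rt
Reagents that add atoms: N-bromosuccinimide, O=C1CCC(=O)N1Br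
Why: Electrophilic aromatic bromination should occur at C2, which is para to one methoxy and ortho to the other, because the position between the two methoxy groups is doubly flanked and has no para donor; one equivalent of NBS limits dibromination.

Step 8
Reactants: 18 2-bromo-1-heptyl-3,5-dimethoxybenzene
Product: 20 2-heptyl-4,6-dimethoxybenzoic acid, via (2-heptyl-4,6-dimethoxyphenyl)lithium 19 (not isolated)
Conditions: n-BuLi, THF, −78 °C; CO2 (g), −78 °C → rt; 1 M HCl
Reagents that add atoms: carbon dioxide, O=C=O
Why: Bromine–lithium exchange generates aryllithium 19 at the carbon fixed by the bromide, and carboxylation with CO2 followed by acidification gives the benzoic acid.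

Step 9
Reactants: 20 2-heptyl-4,6-dimethoxybenzoic acid; 14 benzyl 4-hydroxy-2-methoxy-6-pentylbenzoate
Product: 22 benzyl 4-[(2-heptyl-4,6-dimethoxybenzoyl)oxy]-2-methoxy-6-pentylbenzoate, via mixed trifluoroacetic anhydride 21 (not isolated)
Conditions: TFAA, toluene, rt; then 14, rt
Reagents that add atoms: none
Why: Trifluoroacetic anhydride turns the doubly ortho-substituted, electron-rich acid into mixed anhydride 21, which ionises easily to a hindered acylium ion that O-acylates the phenol (mixed-anhydride esterification of hindered acids, the classical depside coupling), while the benzyl ester and methyl ethers are inert.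

Step 10
Reactants: 22 benzyl 4-[(2-heptyl-4,6-dimethoxybenzoyl)oxy]-2-methoxy-6-pentylbenzoate
Product: 23 4-[(2-heptyl-4,6-dimethoxybenzoyl)oxy]-2-methoxy-6-pentylbenzoic acid
Conditions: H2 (1 atm), 10 % Pd/C, EtOAc, rt
Reagents that add atoms: none
Why: Catalytic hydrogenolysis cleaves the benzylic C–O bond of the benzyl ester under neutral conditions that should leave the aryl ester link, the methyl ethers and both arenes untouched.

**Compound list**

1 | 1-heptyne | CCCCCC#C | starting material
2 | benzyl chloroformate | O=C(Cl)OCc1ccccc1 | starting material
3 | lithium hept-1-yn-1-ide | [Li]C#CCCCCC | intermediate (not isolated)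
4 | benzyl oct-2-ynoate | CCCCCC#CC(=O)OCc1ccccc1 | intermediate
5 | acetyl chloride | CC(=O)Cl | starting material
6 | 1,1-dichloroethene | C=C(Cl)Cl | starting material
7 | 4,4,4-trichlorobutan-2-one | CC(=O)CC(Cl)(Cl)Cl | intermediate (not isolated)
8 | 4,4-dichlorobut-3-en-2-one | CC(=O)C=C(Cl)Cl | intermediate
9 | 4-chloro-4-methoxybut-3-en-2-one (E/Z mixture) | CC(=O)C=C(Cl)OC | intermediate (not isolated)
10 | 4,4-dimethoxybut-3-en-2-one | CC(=O)C=C(OC)OC | intermediate
11 | 1,1-dimethoxy-3-(trimethylsilyloxy)buta-1,3-diene | COC(OC)=CC(=C)O[Si](C)(C)C | intermediate
12 | benzyl 6,6-dimethoxy-2-pentyl-4-(trimethylsilyloxy)cyclohexa-1,4-diene-1-carboxylate | CCCCCC1=C(C(=O)OCc2ccccc2)C(OC)(OC)C=C(O[Si](C)(C)C)C1 | intermediate (not isolated)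
13 | benzyl 2-methoxy-6-pentyl-4-(trimethylsilyloxy)benzoate | CCCCCc1cc(O[Si](C)(C)C)cc(OC)c1C(=O)OCc1ccccc1 | intermediate (not isolated)
14 | benzyl 4-hydroxy-2-methoxy-6-pentylbenzoate | CCCCCc1cc(O)cc(OC)c1C(=O)OCc1ccccc1 | intermediate
15 | 1-bromo-3,5-dimethoxybenzene | COc1cc(Br)cc(OC)c1 | starting material
16 | heptylmagnesium bromide | CCCCCCC[Mg]Br | starting material
17 | 1-heptyl-3,5-dimethoxybenzene | CCCCCCCc1cc(OC)cc(OC)c1 | intermediate
18 | 2-bromo-1-heptyl-3,5-dimethoxybenzene | CCCCCCCc1cc(OC)cc(OC)c1Br | intermediate
19 | (2-heptyl-4,6-dimethoxyphenyl)lithium | CCCCCCCc1cc(OC)cc(OC)c1[Li] | intermediate (not isolated)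
20 | 2-heptyl-4,6-dimethoxybenzoic acid | CCCCCCCc1cc(OC)cc(OC)c1C(=O)O | intermediate
21 | 2-heptyl-4,6-dimethoxybenzoic trifluoroacetic anhydride | CCCCCCCc1cc(OC)cc(OC)c1C(=O)OC(=O)C(F)(F)F | intermediate (not isolated)
22 | benzyl 4-[(2-heptyl-4,6-dimethoxybenzoyl)oxy]-2-methoxy-6-pentylbenzoate | CCCCCCCc1cc(OC)cc(OC)c1C(=O)Oc1cc(CCCCC)c(C(=O)OCc2ccccc2)c(OC)c1 | intermediate
23 | 4-[(2-heptyl-4,6-dimethoxybenzoyl)oxy]-2-methoxy-6-pentylbenzoic acid | CCCCCCCc1cc(OC)cc(OC)c1C(=O)Oc1cc(CCCCC)c(C(=O)O)c(OC)c1 | target

**Count**

Total steps: 10. Longest linear sequence: 6 (steps 2, 3, 4, 5, 9, 10).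

**Steps most likely to fail**

Step 5. The cycloaddition to the β-alkyl ynoate may be slower than thermal decomposition or adventitious hydrolysis of the ketene acetal diene, so that conversion stalls before ring closure. The fallback sets out from 11 and changes the dienophile class from alkyne to allene. Hexanoyl chloride, benzyl (triphenylphosphoranylidene)acetate and Et3N in CH2Cl2 (Wittig reaction of the butylketene formed in the flask) should give racemic benzyl octa-2,3-dienoate F1. Its strained α,β double bond should add 11 in toluene at 60–80 °C with the same orientation, forming the same C2–C3 and C4–C5 bonds, to give benzyl 6,6-dimethoxy-2-pentylidene-4-(trimethylsilyloxy)cyclohex-4-ene-1-carboxylate F2. Dilute HCl in THF should then remove methanol, move the exocyclic double bond into the ring and cleave the silyl group, which brings the route back at 14.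

Step 9. Acyl transfer from the doubly ortho-substituted mixed anhydride to a phenol deactivated by its para ester may be slow, so that O-trifluoroacetylation of the phenol or Friedel–Crafts self-acylation of the electron-rich ring A competes. The fallback sets out from 20 and replaces acid-promoted acylium transfer by acylation of a phenoxide. Oxalyl chloride with catalytic DMF in CH2Cl2 should give 2-heptyl-4,6-dimethoxybenzoyl chloride F3. Phenol 14 is deprotonated separately with NaH in THF to sodium 4-(benzyloxycarbonyl)-3-methoxy-5-pentylphenoxide F4. Combining the two at 0 °C → rt should give the depside ester, so the route is rejoined at 22.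

Step 3. Over-addition of methoxide to the ketene acetal (orthoester formation) or hydrolysis of the acyl ketene acetal to the acetoacetate during isolation may erode the product. The fallback sets out from 5 and builds the same carbon skeleton by C-acylation of a preformed ketene acetal. Acetyl chloride is added to two equivalents of purchased 1,1-dimethoxyethene in Et2O at 0 °C; the second equivalent takes up the HCl as methyl acetate and chloromethane. This should give the acyl ketene acetal under non-aqueous, base-free conditions, bypassing 8 and 9 and returning at 10; it makes no compound outside the list (F0).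

**Further compounds**

F1 | step 5 | benzyl octa-2,3-dienoate (racemic) | CCCCC=C=CC(=O)OCc1ccccc1
F2 | step 5 | benzyl 6,6-dimethoxy-2-pentylidene-4-(trimethylsilyloxy)cyclohex-4-ene-1-carboxylate (racemic, alkene geometry not controlled) | CCCCC=C1CC(O[Si](C)(C)C)=CC(OC)(OC)C1C(=O)OCc1ccccc1
F3 | step 9 | 2-heptyl-4,6-dimethoxybenzoyl chloride | CCCCCCCc1cc(OC)cc(OC)c1C(Cl)=O
F4 | step 9 | sodium 4-(benzyloxycarbonyl)-3-methoxy-5-pentylphenoxide | CCCCCc1cc([O-])cc(OC)c1C(=O)OCc1ccccc1.[Na+]
F0 | step 3 | none | none
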